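**Plan**

- Retrosynthesis cuts the two depside C(=O)–O bonds (ring A acyl to ring B O4, then ring B acyl to ring C O4) and, within ring A, the bonds C3–C4 and C5–C6.
- Enabling feature: ring A is a pentasubstituted benzene whose C1 (ester), C2 (OMe), C3 (O) and C6 (CH3) map onto C5, C4, C3 and C6 of a 2-pyrone-5-carboxylate, while C4 (O) and C5 (H) are the two carbons of a ketene acetal. The methyl and benzyl labels on the three neighbouring oxygens are therefore fixed before the ring exists.
- Forward: benzyloxymalonic acid and allyl acetoacetate give the pyrone. Cycloaddition with ketene dibenzyl acetal, then loss of CO2 and benzyl alcohol, gives ring A. Rings B and C are joined separately from orsellinic acid, the ring A acid is esterified onto ring B, and one hydrogenolysis removes all benzyl groups.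
- Stereochemistry: the target has no stereocentre. The only ones on the route (two bridgeheads of a racemic cycloadduct) vanish on aromatisation.

Key step: step 7

Assumption: the 2-hydroxyls of rings B and C, each hydrogen-bonded to an ortho ester carbonyl, are left unprotected in the last coupling because they acylate far more slowly than a free 4-hydroxyl.

**Route**

Step 1
Reactants: 1 diethyl 2-hydroxymalonate
Product: 2 diethyl 2-(benzyloxy)malonate
Conditions: BnOC(=NH)CCl3 (1.3 equiv), TfOH (cat.), CH2Cl2/cyclohexane, 0 °C to rt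
Reagents that add atoms: benzyl 2,2,2-trichloroacetimidate, N=C(OCc1ccccc1)C(Cl)(Cl)Cl
Why: Acid-catalysed benzyl transfer from the trichloroacetimidate (trichloroacetimidate O-benzylation) etherifies the electron-poor secondary hydroxyl without base, so the acidic malonate C–H and the esters are left alone.

Step 2
Reactants: 2 diethyl 2-(benzyloxy)malonate
Product: 3 2-(benzyloxy)malonic acid
Conditions: KOH (2.5 equiv), EtOH/H2O, 0 °C to rt; then aq. HCl, 0 °C
Reagents that add atoms: potassium hydroxide, [K+].[OH-]
Why: Ester saponification of two unhindered ethyl esters proceeds at room temperature, and cold acidification should give the malonic acid without decarboxylation.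

Step 3
Reactants: 3 2-(benzyloxy)malonic acid; 4 allyl acetoacetate
Product: 6 allyl 3-(benzyloxy)-4-hydroxy-6-methyl-2-oxo-2H-pyran-5-carboxylate, via 2-(benzyloxy)malonyl dichloride 5 (not isolated)
Conditions: (COCl)2 (2.2 equiv), DMF (cat.), CH2Cl2, 0 °C to rt, evaporate; then 4 (1.0 equiv), PhMe, rt to 80 °C, N2 stream
Reagents that add atoms: none
Why: Oxalyl chloride gives the diacid chloride, which should undergo the known annulation of malonyl dichlorides with β-keto esters (C-acylation of the active methylene by one acyl chloride, O-acylation of the ketone enol by the other) to a 4-hydroxy-2-pyrone-5-carboxylate, here with the benzyloxy group at pyrone C3.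

Step 4
Reactants: 6 allyl 3-(benzyloxy)-4-hydroxy-6-methyl-2-oxo-2H-pyran-5-carboxylate
Product: 7 allyl 3-(benzyloxy)-4-methoxy-6-methyl-2-oxo-2H-pyran-5-carboxylate
Conditions: Me2SO4 (1.5 equiv), K2CO3 (2 equiv), acetone, reflux
Reagents that add atoms: dimethyl sulfate, COS(=O)(=O)OC
Why: Williamson-type O-methylation of the vinylogous acid with a hard electrophile is the standard way from 4-hydroxy-2-pyrones to 4-methoxy-2-pyrones, and both carbons flanking the hydroxyl are already substituted.

Step 5
Reactants: 8 bromoacetaldehyde diethyl acetal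
Product: 9 2-bromo-1,1-bis(benzyloxy)ethane (bromoacetaldehyde dibenzyl acetal)
Conditions: BnOH (2.2 equiv), TsOH·H2O (cat.), 110 °C, EtOH distilled off; then vacuum distillation
Reagents that add atoms: benzyl alcohol, OCc1ccccc1
Why: Acid-catalysed transacetalisation is driven to the dibenzyl acetal by distilling out the ethanol.

Step 6
Reactants: 9 2-bromo-1,1-bis(benzyloxy)ethane
Product: 10 1,1-bis(benzyloxy)ethene (ketene dibenzyl acetal)
Conditions: KOtBu (1.3 equiv), THF, 0 °C to rt; filtered and concentrated in base-washed glass, used directly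
Reagents that add atoms: none
Why: E2 dehydrobromination of an α-bromo acetal by tert-butoxide is the classical ketene acetal synthesis, the acetal C–H being the only proton that can leave with bromide.

Step 7
Reactants: 7 allyl 3-(benzyloxy)-4-methoxy-6-methyl-2-oxo-2H-pyran-5-carboxylate; 10 1,1-bis(benzyloxy)ethene
Product: 13 allyl 3,4-bis(benzyloxy)-2-methoxy-6-methylbenzoate, via bridged lactone 11 (not isolated), via cyclohexadiene ketal 12 (not isolated)
Conditions: 10 (4 equiv), PhMe, 110–130 °C, sealed tube, base-washed glass, N2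
Reagents that add atoms: none
Why: The ester-bearing pyrone is an electron-poor diene and the acetal an electron-rich alkene, so a concerted but asynchronous inverse-electron-demand (4+2) cycloaddition across pyrone C3 and C6 should give the bridged lactone 11; retro-(4+2) loss of CO2 then gives diene 12, and 1,2-elimination of benzyl alcohol (H from the new CH2, OBn from the acetal carbon) aromatises it. The closest known reaction type is the Diels–Alder, decarboxylation and alcohol-loss sequence of 2-pyrone-5-carboxylates (coumalates) with ketene acetals, which gives para-alkoxybenzoates. Ring A is closed by intermolecular (4+2) cycloaddition, its C5–C6 and C3–C4 bonds forming in one operation from four pyrone carbons and the two acetal carbons, with the lactone bridge as a transient second ring. No stereocentre is kept: the two bridgeheads of racemic 11 become aromatic carbons. The selectivity needed is regiochemical and is secured by polarisation, since the nucleophilic CH2 of the acetal bonds to pyrone C6 (β-carbon of the C5 acrylate unit and vinylogous terminus of the lactone carbonyl), which puts the acetal carbon on C3 and its oxygen para to the ester. The oxygen donors at pyrone C3 and C4 and the C6 methyl slow the addition, hence heat and excess acetal, with the temperature held below that at which benzyl ketene acetals may isomerise by 1,3-benzyl shift.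

Step 8
Reactants: 13 allyl 3,4-bis(benzyloxy)-2-methoxy-6-methylbenzoate
Product: 14 3,4-bis(benzyloxy)-2-methoxy-6-methylbenzoic acid
Conditions: Pd(PPh3)4 (5 mol %), morpholine (5 equiv), THF, rt; acidic work-up
Reagents that add atoms: none
Why: Tsuji–Trost deallylation, in which zerovalent palladium ionises the allyl ester to a π-allyl complex that morpholine captures, cleaves the ester at the allyl carbon and so is indifferent to the two ortho substituents that would block saponification, and it leaves benzyl ethers alone.

Step 9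
Reactants: 15 orsellinic acid (2,4-dihydroxy-6-methylbenzoic acid)
Product: 16 benzyl 2,4-dihydroxy-6-methylbenzoate (benzyl orsellinate)
Conditions: BnBr (1.05 equiv), KHCO3 (1.2 equiv), DMF, rt
Reagents that add atoms: benzyl bromide, BrCc1ccccc1
Why: SN2 O-alkylation of the carboxylate is selective because hydrogen carbonate deprotonates the acid but not the phenols.

Step 10
Reactants: 16 benzyl 2,4-dihydroxy-6-methylbenzoate
Product: 17 benzyl 2,4-bis(methoxymethoxy)-6-methylbenzoate
Conditions: NaH (2.5 equiv), MeOCH2Cl (2.6 equiv), DMF, 0 °C to rt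
Reagents that add atoms: chloromethyl methyl ether, COCCl
Why: Williamson etherification of both sodium phenoxides gives the bis(methoxymethyl) ether, the strong base being needed for the chelated 2-hydroxyl.

Step 11
Reactants: 17 benzyl 2,4-bis(methoxymethoxy)-6-methylbenzoate
Product: 18 2,4-bis(methoxymethoxy)-6-methylbenzoic acid
Conditions: H2 (1 atm), Pd/C (10 wt %), EtOAc, rt
Reagents that add atoms: none
Why: Hydrogenolysis of the benzylic C–O bond frees the hindered acid without hydroxide, and methoxymethyl acetals are inert to it.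

Step 12
Reactants: 18 2,4-bis(methoxymethoxy)-6-methylbenzoic acid; 16 benzyl 2,4-dihydroxy-6-methylbenzoate
Product: 19 benzyl 4-{[2,4-bis(methoxymethoxy)-6-methylbenzoyl]oxy}-2-hydroxy-6-methylbenzoate
Conditions: DCC (1.1 equiv), DMAP (0.1 equiv), CH2Cl2, 0 °C to rt
Reagents that add atoms: none
Why: Steglich esterification should acylate the free 4-hydroxyl of 16, its 2-hydroxyl being hydrogen-bonded to the ester carbonyl and flanked by it.

Step 13
Reactants: 19 benzyl 4-{[2,4-bis(methoxymethoxy)-6-methylbenzoyl]oxy}-2-hydroxy-6-methylbenzoate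
Product: 20 benzyl 4-[(2,4-dihydroxy-6-methylbenzoyl)oxy]-2-hydroxy-6-methylbenzoate (benzyl lecanorate)
Conditions: 6 M aq. HCl, THF, 40 °C
Reagents that add atoms: none
Why: Acid hydrolysis cleaves the two aryl methoxymethyl acetals under conditions to which the di-ortho-substituted aryl ester and the benzyl ester are stable.

Step 14
Reactants: 14 3,4-bis(benzyloxy)-2-methoxy-6-methylbenzoic acid; 20 benzyl 4-[(2,4-dihydroxy-6-methylbenzoyl)oxy]-2-hydroxy-6-methylbenzoate
Product: 21 benzyl 4-{[4-({[3,4-bis(benzyloxy)-2-methoxy-6-methylphenyl]carbonyl}oxy)-2-hydroxy-6-methylbenzoyl]oxy}-2-hydroxy-6-methylbenzoate (protected tridepside)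
Conditions: (CF3CO)2O (4 equiv), PhMe/CH2Cl2, 0 °C to rt
Reagents that add atoms: none
Why: Esterification through the mixed trifluoroacetic anhydride, the standard depside coupling for di-ortho-substituted benzoic acids, should acylate only the ring B 4-hydroxyl because the two 2-hydroxyls are chelated to their ortho carbonyls.

Step 15
Reactants: 21 protected tridepside
Product: 22 4-{[4-({[3,4-dihydroxy-2-methoxy-6-methylphenyl]carbonyl}oxy)-2-hydroxy-6-methylbenzoyl]oxy}-2-hydroxy-6-methylbenzoic acid (target)
Conditions: H2 (1 atm), Pd/C (10 wt %), EtOAc/THF, rt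
Reagents that add atoms: none
Why: Hydrogenolysis removes the benzyl ester and both benzyl ethers in one operation while the aryl esters and the aryl methyl ether are untouched.

**Compound list**

1 | diethyl 2-hydroxymalonate | CCOC(=O)C(O)C(=O)OCC | starting material
2 | diethyl 2-(benzyloxy)malonate | CCOC(=O)C(OCc1ccccc1)C(=O)OCC | intermediate
3 | 2-(benzyloxy)malonic acid | OC(=O)C(OCc1ccccc1)C(=O)O | intermediate
4 | allyl acetoacetate | CC(=O)CC(=O)OCC=C | starting material
5 | 2-(benzyloxy)malonyl dichloride (formed in the flask) | ClC(=O)C(OCc1ccccc1)C(Cl)=O | intermediate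
6 | allyl 3-(benzyloxy)-4-hydroxy-6-methyl-2-oxo-2H-pyran-5-carboxylate | CC1=C(C(=O)OCC=C)C(O)=C(OCc2ccccc2)C(=O)O1 | intermediate
7 | allyl 3-(benzyloxy)-4-methoxy-6-methyl-2-oxo-2H-pyran-5-carboxylate | CC1=C(C(=O)OCC=C)C(OC)=C(OCc2ccccc2)C(=O)O1 | intermediate
8 | bromoacetaldehyde diethyl acetal | CCOC(CBr)OCC | starting material
9 | 2-bromo-1,1-bis(benzyloxy)ethane | BrCC(OCc1ccccc1)OCc1ccccc1 | intermediate
10 | 1,1-bis(benzyloxy)ethene | C=C(OCc1ccccc1)OCc1ccccc1 | intermediate
11 | allyl 4,8,8-tris(benzyloxy)-5-methoxy-1-methyl-3-oxo-2-oxabicyclo[2.2.2]oct-5-ene-6-carboxylate (racemate, one enantiomer written; formed in the flask) | C[C@]12OC(=O)[C@](OCc3ccccc3)(C(OC)=C1C(=O)OCC=C)C(OCc3ccccc3)(OCc3ccccc3)C2 | intermediate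
12 | allyl 4,4,5-tris(benzyloxy)-6-methoxy-2-methylcyclohexa-1,5-diene-1-carboxylate (formed in the flask) | CC1=C(C(=O)OCC=C)C(OC)=C(OCc2ccccc2)C(OCc2ccccc2)(OCc2ccccc2)C1 | intermediate
13 | allyl 3,4-bis(benzyloxy)-2-methoxy-6-methylbenzoate | COc1c(OCc2ccccc2)c(OCc2ccccc2)cc(C)c1C(=O)OCC=C | intermediate
14 | 3,4-bis(benzyloxy)-2-methoxy-6-methylbenzoic acid | COc1c(OCc2ccccc2)c(OCc2ccccc2)cc(C)c1C(=O)O | intermediate
15 | orsellinic acid (2,4-dihydroxy-6-methylbenzoic acid) | Cc1cc(O)cc(O)c1C(=O)O | starting material
16 | benzyl 2,4-dihydroxy-6-methylbenzoate | Cc1cc(O)cc(O)c1C(=O)OCc1ccccc1 | intermediate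
17 | benzyl 2,4-bis(methoxymethoxy)-6-methylbenzoate | COCOc1cc(C)c(C(=O)OCc2ccccc2)c(OCOC)c1 | intermediate
18 | 2,4-bis(methoxymethoxy)-6-methylbenzoic acid | COCOc1cc(C)c(C(=O)O)c(OCOC)c1 | intermediate
19 | benzyl 4-{[2,4-bis(methoxymethoxy)-6-methylbenzoyl]oxy}-2-hydroxy-6-methylbenzoate | COCOc1cc(C)c(C(=O)Oc2cc(C)c(C(=O)OCc3ccccc3)c(O)c2)c(OCOC)c1 | intermediate
20 | benzyl 4-[(2,4-dihydroxy-6-methylbenzoyl)oxy]-2-hydroxy-6-methylbenzoate | Cc1cc(O)cc(O)c1C(=O)Oc1cc(C)c(C(=O)OCc2ccccc2)c(O)c1 | intermediate
21 | benzyl ester of the tridepside with ring A as its 3,4-dibenzyl ether | COc1c(OCc2ccccc2)c(OCc2ccccc2)cc(C)c1C(=O)Oc1cc(C)c(C(=O)Oc2cc(C)c(C(=O)OCc3ccccc3)c(O)c2)c(O)c1 | intermediate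
22 | CNP0277338.0, the tridepside acid | COc1c(O)c(O)cc(C)c1C(=O)Oc1cc(C)c(C(=O)Oc2cc(C)c(C(=O)O)c(O)c2)c(O)c1 | target

**Count**

Total steps: 15. Longest linear sequence: 8 steps (1, 2, 3, 4, 7, 8, 14, 15) from diethyl 2-hydroxymalonate; the didepside branch (9 to 13) and the acetal branch (5, 6) are shorter.

**Steps most likely to fail**

First, step 7. The cycloaddition may be too slow, because the oxygen donors at pyrone C3 and C4 raise the diene LUMO and the C6 methyl hinders the first bond. At the temperature then needed, the dibenzyl acetal could be consumed by 1,3-benzyl shift or polymerisation before it adds. The fallback sets out from 7 and changes the dienophile to a ketene bis(silyl) acetal, which is more electron-rich and has no benzyl group to migrate. The acetal 1,1-bis(trimethylsilyloxy)ethene F1, made from trimethylsilyl acetate with LiN(iPr)2 and Me3SiCl in THF at −78 °C, would be heated with 7 in toluene. The bridged lactone allyl 4-(benzyloxy)-5-methoxy-1-methyl-3-oxo-8,8-bis(trimethylsilyloxy)-2-oxabicyclo[2.2.2]oct-5-ene-6-carboxylate F2 should lose CO2 to the diene allyl 5-(benzyloxy)-6-methoxy-2-methyl-4,4-bis(trimethylsilyloxy)cyclohexa-1,5-diene-1-carboxylate F3. That diene loses trimethylsilanol to give allyl 3-(benzyloxy)-2-methoxy-6-methyl-4-(trimethylsilyloxy)benzoate F4. Dilute aqueous acid in THF then frees the phenol allyl 3-(benzyloxy)-4-hydroxy-2-methoxy-6-methylbenzoate F5, and benzylation (BnBr, K2CO3, DMF) returns to the route at 13.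

Second, step 3. The α-benzyloxy diacid chloride may lose HCl to a chlorocarbonyl ketene that oligomerises, or the malonic acid may decarboxylate during activation, so that little annulation takes place. The fallback sets out from 2 and builds the pyrone stepwise. One ester is saponified (KOH, 1 equiv, EtOH, 0 °C) to 2-(benzyloxy)-3-ethoxy-3-oxopropanoic acid F6, which oxalyl chloride converts into ethyl 2-(benzyloxy)-3-chloro-3-oxopropanoate F7. C-acylation of the magnesium enolate of 4 (MgCl2, pyridine, CH2Cl2, 0 °C) gives allyl 2-acetyl-4-(benzyloxy)-5-ethoxy-3,5-dioxopentanoate F8. DBU in warm toluene then closes the lactone from the acetyl enol oxygen onto the ethyl ester with loss of ethanol, returning to the route at 6.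

Third, step 14. Acylation may not stay on one oxygen: the di-ortho-substituted acyl donor reacts slowly, so the chelated 2-hydroxyls of 20 could compete, or the trifluoroacetic acid formed could scramble the depside bond already present. The fallback sets out from 14 and reverses the order of assembly, so that the hindered acylation meets a diphenol and no depside bond yet exists. Compound 15 is converted (allyl bromide, KHCO3, DMF) into allyl 2,4-dihydroxy-6-methylbenzoate F9. Coupling of 14 with F9 (trifluoroacetic anhydride, toluene) gives allyl 4-{[3,4-bis(benzyloxy)-2-methoxy-6-methylbenzoyl]oxy}-2-hydroxy-6-methylbenzoate F10. Pd(PPh3)4 and morpholine release 4-{[3,4-bis(benzyloxy)-2-methoxy-6-methylbenzoyl]oxy}-2-hydroxy-6-methylbenzoic acid F11, and Steglich coupling of F11 with 16 (DCC, DMAP, CH2Cl2) returns to the route at 21.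

**Further compounds**

F1 | step 7 | 1,1-bis(trimethylsilyloxy)ethene | C=C(O[Si](C)(C)C)O[Si](C)(C)C
F2 | step 7 | allyl 4-(benzyloxy)-5-methoxy-1-methyl-3-oxo-8,8-bis(trimethylsilyloxy)-2-oxabicyclo[2.2.2]oct-5-ene-6-carboxylate (racemate, one enantiomer written) | C[C@]12OC(=O)[C@](OCc3ccccc3)(C(OC)=C1C(=O)OCC=C)C(O[Si](C)(C)C)(O[Si](C)(C)C)C2
F3 | step 7 | allyl 5-(benzyloxy)-6-methoxy-2-methyl-4,4-bis(trimethylsilyloxy)cyclohexa-1,5-diene-1-carboxylate | CC1=C(C(=O)OCC=C)C(OC)=C(OCc2ccccc2)C(O[Si](C)(C)C)(O[Si](C)(C)C)C1
F4 | step 7 | allyl 3-(benzyloxy)-2-methoxy-6-methyl-4-(trimethylsilyloxy)benzoate | COc1c(OCc2ccccc2)c(O[Si](C)(C)C)cc(C)c1C(=O)OCC=C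
F5 | step 7 | allyl 3-(benzyloxy)-4-hydroxy-2-methoxy-6-methylbenzoate | COc1c(OCc2ccccc2)c(O)cc(C)c1C(=O)OCC=C
F6 | step 3 | 2-(benzyloxy)-3-ethoxy-3-oxopropanoic acid (racemic) | CCOC(=O)C(OCc1ccccc1)C(=O)O
F7 | step 3 | ethyl 2-(benzyloxy)-3-chloro-3-oxopropanoate (racemic) | CCOC(=O)C(OCc1ccccc1)C(Cl)=O
F8 | step 3 | allyl 2-acetyl-4-(benzyloxy)-5-ethoxy-3,5-dioxopentanoate (stereoisomer and enol mixture) | CCOC(=O)C(OCc1ccccc1)C(=O)C(C(C)=O)C(=O)OCC=C
F9 | step 14 | allyl 2,4-dihydroxy-6-methylbenzoate | Cc1cc(O)cc(O)c1C(=O)OCC=C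
F10 | step 14 | allyl 4-{[3,4-bis(benzyloxy)-2-methoxy-6-methylbenzoyl]oxy}-2-hydroxy-6-methylbenzoate | COc1c(OCc2ccccc2)c(OCc2ccccc2)cc(C)c1C(=O)Oc1cc(C)c(C(=O)OCC=C)c(O)c1
F11 | step 14 | 4-{[3,4-bis(benzyloxy)-2-methoxy-6-methylbenzoyl]oxy}-2-hydroxy-6-methylbenzoic acid | COc1c(OCc2ccccc2)c(OCc2ccccc2)cc(C)c1C(=O)Oc1cc(C)c(C(=O)O)c(O)c1
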